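The strategy rests on one feature. The p-mentha-1,8-diene ring (1-methyl-4-isopropenylcyclohex-1-ene) carries an acyclic quaternary carbon at C3, between vinylic C2-H and isopropenyl-bearing C4. The methyl group, the (E)-4,8-dimethylnona-3,7-dienyl arm and the first two chain carbons on that carbon make up a farnesyl skeleton bonded through its C3, and ring C3 is C6 of carvone.
Disconnection 1 (made last): the CH2-CH(CH3)-CH=CH2 terminus is removed through boron chemistry (Zweifel vinylation, reagent-controlled lithiation-borylation, Matteson CH2 insertion, hydroboration), leaving a vinyl group on the quaternary carbon.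
Disconnection 2: the ring C1=C2 alkene comes from a ketone at ring C2 through its enol triflate, enolised toward the methyl-bearing carbon.
Disconnection 3 (key): a retro-Claisen cut of the ring C3-quaternary carbon bond leads to the (2E,6E)-farnesyl enol ether of (5S)-dihydrocarvone, generated in situ from the dimethyl ketal and farnesol.
Rings: none is formed. The only ring is bought with (S)-carvone, whose stereocentre relays to the two new adjacent centres.

Key step: step 3

Assumption: isomerically pure (2E,6E)-farnesol and (+)-sparteine free base are taken as purchasable. The methyl epimers at carvone C2 are carried together because that carbon ends up sp2. Carvone numbering is used for the ring up to step 5: C1 carbonyl, C2 methyl-bearing, C5 isopropenyl-bearing, C6 between C1 and C5.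

Step 1
Reactants: 1 (S)-(+)-carvone
Product: 2 (5S)-dihydrocarvone [(2RS,5S)-2-methyl-5-(prop-1-en-2-yl)cyclohexan-1-one; both C2 epimers]
Conditions: Zn dust, KOH, MeOH/H2O, reflux
Reagents that add atoms: none
Why: In this dissolving-metal conjugate reduction, zinc in aqueous alcoholic base transfers electrons only to the conjugated enone, so the isolated isopropenyl group and C5 are untouched, and the C2 centre formed unselectively on enolate protonation does not matter because it is erased in step 4.

Step 2
Reactants: 2 (5S)-dihydrocarvone
Product: 3 dihydrocarvone dimethyl ketal [(5S)-1,1-dimethoxy-2-methyl-5-(prop-1-en-2-yl)cyclohexane; C2 epimers]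
Conditions: HC(OMe)3, MeOH, PPTS (cat.), 23 °C; Et3N quench, distillation
Reagents that add atoms: trimethyl orthoformate, COC(OC)OC; methanol (solvent, exchanges with the orthoformate), CO
Why: This is an acid-catalysed ketalisation in which the orthoformate consumes the water, and the pyridinium acid is too weak to protonate the isopropenyl group or to disturb C5.

Step 3
Reactants: 3 dihydrocarvone dimethyl ketal; 4 (2E,6E)-farnesol
Product: 7 C25 ketone (2S,3S,6RS)-6-methyl-3-(prop-1-en-2-yl)-2-[(3R,6E)-3,7,11-trimethyldodeca-1,6,10-trien-3-yl]cyclohexan-1-one, via mixed methyl farnesyl ketal 5 (not isolated), via farnesyl enol ether 6 (not isolated)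
Conditions: 3 (2 equiv), 4 (1 equiv), EtCO2H (0.1 equiv), xylenes, 110 to 140 °C, MeOH distilled off continuously
Reagents that add atoms: none
Why: Propionic acid ionises 3 to its oxocarbenium ion, farnesol is captured to give 5, and loss of the second methanol gives allyl enol ethers that interconvert (C2 epimers included) through the same cation, after which the C1=C6 isomer 6 undergoes a concerted, doubly suprafacial [3,3] shift that bonds ring C6 to farnesyl C3, breaks the allylic C-O bond and irreversibly releases the ketone and the vinyl group. The closest known reaction types are the ketal (mixed-acetal) Claisen rearrangement of cyclohexanone ketals with allylic alcohols and the Johnson orthoester Claisen of geraniol and farnesol, which builds the same C3 quaternary carbon under equally weak acid and heat without damage to the polyene. No ring is closed, since the six-membered array exists only in the transition state. The ring centre C6 is controlled by the neighbouring C5 isopropenyl group, which shields one face of the C1=C6 bond, so the allyl terminus should bond anti to it and give the trans-5,6 relationship, as in alkylations of 3-substituted cyclohexanone enolates. The quaternary centre is tied to C6 by the chair transition state: the ring holds C5 trans to oxygen (equatorial), the 2E alkene places the homogeranyl arm equatorial and the methyl axial, and this pairing maps onto the (R)-configured vinyl-bearing carbon that becomes the (S)-centre of the target. The step needs regio-, face and chair/boat selectivity, and these should be secured as follows: the C1=C2 enol ether would have to join two fully substituted carbons and should drain back through the equilibrium, the isopropenyl group blocks the syn face, and an acyclic allyl unit reacting across an endocyclic enol ether keeps its central carbon away from the ring only in the chair.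

Step 4
Reactants: 7 C25 ketone
Product: 9 enol triflate (5S,6S)-2-methyl-5-(prop-1-en-2-yl)-6-[(3R,6E)-3,7,11-trimethyldodeca-1,6,10-trien-3-yl]cyclohex-1-en-1-yl trifluoromethanesulfonate, via potassium enolate 8 (not isolated)
Conditions: KN(SiMe3)2, THF, -78 to 0 °C; Comins reagent, -78 to 23 °C
Reagents that add atoms: Comins reagent, N-(5-chloropyridin-2-yl)bis(trifluoromethanesulfonimide), Clc1ccc(nc1)N(S(=O)(=O)C(F)(F)F)S(=O)(=O)C(F)(F)F
Why: In this enol triflate synthesis by regioselective enolisation, the C6-H is buried between the quaternary carbon and C5 and its enolate would suffer severe allylic strain, so the amide base should remove the C2-H of either epimer, and O-sulfonylation then fixes the alkene at C1=C2 and erases the C2 centre.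

Step 5
Reactants: 9 enol triflate
Product: 10 C25 pentaene (3S,4S)-1-methyl-4-(prop-1-en-2-yl)-3-[(3R,6E)-3,7,11-trimethyldodeca-1,6,10-trien-3-yl]cyclohex-1-ene
Conditions: Pd(OAc)2 (5 mol %), PPh3 (10 mol %), HCO2H, Et3N, DMF, 60 °C
Reagents that add atoms: none
Why: In this palladium-catalysed formate hydrogenolysis of an enol triflate, oxidative addition of zerovalent palladium, exchange of triflate for formate, loss of CO2 and C-H reductive elimination replace OTf by H with the alkene locked in place, and neither the isolated alkenes nor the stereocentres are affected.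

Step 6
Reactants: 10 C25 pentaene
Product: 11 primary pinacol boronate 2-{(3S,6E)-3,7,11-trimethyl-3-[(1S,6S)-3-methyl-6-(prop-1-en-2-yl)cyclohex-2-en-1-yl]dodeca-6,10-dien-1-yl}-4,4,5,5-tetramethyl-1,3,2-dioxaborolane
Conditions: HBpin (1.1 equiv), [Ir(cod)Cl]2 (1.5 mol %), dppm (3 mol %), CH2Cl2, 23 °C
Reagents that add atoms: pinacolborane, [H]B1OC(C)(C)C(C)(C)O1
Why: In iridium-catalysed anti-Markovnikov hydroboration, coordination and insertion depend far more on the substitution pattern of the alkene than on allylic branching, so with little excess borane only the single monosubstituted alkene should react, at its terminal carbon, leaving the crowded isopropenyl group and the three trisubstituted alkenes.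

Step 7
Reactants: 11 primary pinacol boronate; 12 bromochloromethane
Product: 15 homologated primary pinacol boronate 2-{(4S,7E)-4,8,12-trimethyl-4-[(1S,6S)-3-methyl-6-(prop-1-en-2-yl)cyclohex-2-en-1-yl]trideca-7,11-dien-1-yl}-4,4,5,5-tetramethyl-1,3,2-dioxaborolane, via chloromethyllithium 13 (not isolated), via chloromethyl boronate complex 14 (not isolated)
Conditions: 12 (2 equiv), n-BuLi (1.8 equiv, added last), THF, -78 to 23 °C
Reagents that add atoms: none
Why: In this Matteson homologation, bromine-lithium exchange in the presence of the boronate gives the carbenoid, which adds to boron at once, and on warming the primary alkyl group migrates and expels chloride, while the alkenes are inert and no stereocentre is involved.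

Step 8
Reactants: 16 ethanol
Product: 17 ethyl 2,4,6-triisopropylbenzoate
Conditions: 2,4,6-triisopropylbenzoyl chloride, pyridine, DMAP (cat.), EtOH, reflux
Reagents that add atoms: 2,4,6-triisopropylbenzoyl chloride, CC(C)c1cc(C(C)C)c(C(=O)Cl)c(C(C)C)c1
Why: This is an acylation of a small primary alcohol used in excess, and heating with pyridine overcomes the ortho shielding of the acid chloride, the same shielding that later protects the ester carbonyl from the alkyllithium.

Step 9
Reactants: 15 homologated primary pinacol boronate; 17 ethyl 2,4,6-triisopropylbenzoate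
Product: 20 secondary (S)-boronate 2-{(2S,6S,9E)-6,10,14-trimethyl-6-[(1S,6S)-3-methyl-6-(prop-1-en-2-yl)cyclohex-2-en-1-yl]pentadeca-9,13-dien-2-yl}-4,4,5,5-tetramethyl-1,3,2-dioxaborolane, via (R)-1-lithioethyl ester 18 (not isolated), via lithium boronate complex 19 (not isolated)
Conditions: 17 (1.4 equiv), (+)-sparteine (1.4 equiv), s-BuLi (1.3 equiv), Et2O, -78 °C; 15, -78 °C; then 35 °C
Reagents that add atoms: none
Why: In this lithiation-borylation, s-BuLi/(+)-sparteine removes the pro-R proton of the OCH2 group to give a configurationally stable (R)-carbenoid, which is borylated with retention, and antiperiplanar 1,2-migration of the primary alkyl group with inversion then expels the hindered benzoate, so the (S)-CH(CH3)B centre is set by the reagent alone.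

Step 10
Reactants: 20 secondary (S)-boronate; 21 vinylmagnesium bromide
Product: 24 target CNP0208273.1 (3S,4S)-1-methyl-4-(prop-1-en-2-yl)-3-[(3S,7S,10E)-3,7,11,15-tetramethylhexadeca-1,10,14-trien-7-yl]cyclohex-1-ene, via vinyl boronate complex 22 (not isolated), via beta-iodo boronate 23 (not isolated)
Conditions: CH2=CHMgBr (4 equiv), THF, 23 °C; I2, MeOH/THF, -78 °C; NaOMe, MeOH, -78 to 23 °C; aq. Na2S2O3
Reagents that add atoms: none
Why: In this Zweifel olefination, the electron-rich vinyl boronate complex is iodinated much faster than the neutral alkenes at low temperature, the secondary alkyl group migrates to the adjacent carbon with retention, and methoxide-induced anti elimination of boron and iodide releases the terminal vinyl group on the intact (S)-methine.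

Compound list
1 | (S)-(+)-carvone, (5S)-2-methyl-5-(prop-1-en-2-yl)cyclohex-2-en-1-one | CC1=CC[C@@H](CC1=O)C(C)=C | starting material
2 | (5S)-dihydrocarvone, both C2 epimers | CC1CC[C@@H](CC1=O)C(C)=C | intermediate
3 | dihydrocarvone dimethyl ketal, (5S)-1,1-dimethoxy-2-methyl-5-(prop-1-en-2-yl)cyclohexane | CC1CC[C@@H](CC1(OC)OC)C(C)=C | intermediate
4 | (2E,6E)-farnesol | CC(C)=CCC/C(C)=C/CC/C(C)=C/CO | starting material
5 | mixed methyl (2E,6E)-farnesyl ketal of (5S)-dihydrocarvone (not isolated) | CC1CC[C@@H](CC1(OC)OC/C=C(\C)CC/C=C(\C)CCC=C(C)C)C(C)=C | intermediate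
6 | (3S)-6-methyl-3-(prop-1-en-2-yl)-1-[(2E,6E)-farnesyloxy]cyclohex-1-ene, less substituted enol ether (not isolated) | CC1CC[C@@H](C=C1OC/C=C(\C)CC/C=C(\C)CCC=C(C)C)C(C)=C | intermediate
7 | C25 ketone, (2S,3S,6RS)-6-methyl-3-(prop-1-en-2-yl)-2-[(3R,6E)-3,7,11-trimethyldodeca-1,6,10-trien-3-yl]cyclohexan-1-one | C=C[C@@](C)(CC/C=C(\C)CCC=C(C)C)[C@H]1C(=O)C(C)CC[C@@H]1C(=C)C | intermediate
8 | potassium enolate of 7 toward the methyl-bearing carbon (not isolated) | [K+].C=C[C@@](C)(CC/C=C(\C)CCC=C(C)C)[C@H]1C([O-])=C(C)CC[C@@H]1C(=C)C | intermediate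
9 | enol triflate of 7 (C1=C2, carvone numbering) | C=C[C@@](C)(CC/C=C(\C)CCC=C(C)C)[C@H]1C(OS(=O)(=O)C(F)(F)F)=C(C)CC[C@@H]1C(=C)C | intermediate
10 | C25 pentaene, (3S,4S)-1-methyl-4-(prop-1-en-2-yl)-3-[(3R,6E)-3,7,11-trimethyldodeca-1,6,10-trien-3-yl]cyclohex-1-ene | C=C[C@@](C)(CC/C=C(\C)CCC=C(C)C)[C@H]1C=C(C)CC[C@@H]1C(=C)C | intermediate
11 | primary pinacol boronate (quaternary C-CH2CH2-Bpin) | CC1(C)OB(CC[C@@](C)(CC/C=C(\C)CCC=C(C)C)[C@H]2C=C(C)CC[C@@H]2C(=C)C)OC1(C)C | intermediate
12 | bromochloromethane | ClCBr | starting material
13 | chloromethyllithium (not isolated) | [Li]CCl | intermediate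
14 | lithium chloromethyl boronate complex of 11 (not isolated) | [Li+].CC1(C)O[B-](CCl)(CC[C@@](C)(CC/C=C(\C)CCC=C(C)C)[C@H]2C=C(C)CC[C@@H]2C(=C)C)OC1(C)C | intermediate
15 | homologated primary pinacol boronate (quaternary C-CH2CH2CH2-Bpin) | CC1(C)OB(CCC[C@@](C)(CC/C=C(\C)CCC=C(C)C)[C@H]2C=C(C)CC[C@@H]2C(=C)C)OC1(C)C | intermediate
16 | ethanol | CCO | starting material
17 | ethyl 2,4,6-triisopropylbenzoate | CCOC(=O)c1c(C(C)C)cc(C(C)C)cc1C(C)C | intermediate
18 | (R)-1-lithioethyl 2,4,6-triisopropylbenzoate, (+)-sparteine complex (not isolated) | [Li][C@H](C)OC(=O)c1c(C(C)C)cc(C(C)C)cc1C(C)C | intermediate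
19 | lithium boronate complex of 15 with 18 (not isolated) | [Li+].CC1(C)O[B-](CCC[C@@](C)(CC/C=C(\C)CCC=C(C)C)[C@H]2C=C(C)CC[C@@H]2C(=C)C)([C@H](C)OC(=O)c3c(C(C)C)cc(C(C)C)cc3C(C)C)OC1(C)C | intermediate
20 | secondary (S)-pinacol boronate carrying the remote methyl centre | CC1(C)OB(OC1(C)C)[C@@H](C)CCC[C@@](C)(CC/C=C(\C)CCC=C(C)C)[C@H]2C=C(C)CC[C@@H]2C(=C)C | intermediate
21 | vinylmagnesium bromide | C=C[Mg]Br | starting material
22 | bromomagnesium vinyl boronate complex of 20 (not isolated) | [Mg+2].[Br-].C=C[B-]1(OC(C)(C)C(C)(C)O1)[C@@H](C)CCC[C@@](C)(CC/C=C(\C)CCC=C(C)C)[C@H]2C=C(C)CC[C@@H]2C(=C)C | intermediate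
23 | beta-iodo boronate after 1,2-migration, epimers at the boron-bearing carbon (not isolated) | ICC(B1OC(C)(C)C(C)(C)O1)[C@@H](C)CCC[C@@](C)(CC/C=C(\C)CCC=C(C)C)[C@H]2C=C(C)CC[C@@H]2C(=C)C | intermediate
24 | CNP0208273.1, (3S,4S)-1-methyl-4-(prop-1-en-2-yl)-3-[(3S,7S,10E)-3,7,11,15-tetramethylhexadeca-1,10,14-trien-7-yl]cyclohex-1-ene | C=C[C@@H](C)CCC[C@@](C)(CC/C=C(\C)CCC=C(C)C)[C@H]1C=C(C)CC[C@@H]1C(=C)C | target

Total step count: 10 (nine on the main line and one for ester 17).
Longest linear sequence: 9 steps, from 1 to 24 (steps 1 to 7, 9 and 10).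

Steps most likely to fail

Step 3.
- What may go wrong: the equilibrating enol ether pool may drain through the more substituted isomer, forming the bond at the methyl-bearing carbon. Prolonged acid and heat may ionise or isomerise the allylic alcohol. Face or chair selectivity may erode next to the isopropenyl group.
- Fallback, from 2 (with 4) and back at 7: compound 2 is condensed with 2,4,6-triisopropylbenzenesulfonyl hydrazide to give dihydrocarvone trisylhydrazone F1. A Shapiro reaction (n-BuLi, 2 equiv, THF/TMEDA, -78 to 0 °C) deprotonates only the CH2 side and gives the less substituted cyclohexenyllithium F2. Iodine converts this into (3S)-1-iodo-6-methyl-3-(prop-1-en-2-yl)cyclohex-1-ene F3. Copper-catalysed C-O coupling of F3 with 4 (CuI, 3,4,7,8-tetramethyl-1,10-phenanthroline, Cs2CO3, o-xylene, 120 to 140 °C) builds enol ether 6 as one regioisomer. The medium is basic, so 6 cannot equilibrate, and it rearranges to 7 in the same pot.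

Step 6.
- What may go wrong: the neopentylic position of the vinyl group slows its hydroboration, so the isopropenyl group may compete and double borylation may follow.
- Fallback, from 10 and back at 15: an aldehyde-selective nitrite-modified Wacker oxidation (PdCl2(PhCN)2, CuCl2·2H2O, AgNO2, t-BuOH/MeNO2, O2) addresses only monosubstituted alkenes and, next to a quaternary carbon, places oxygen at the terminus. It gives (3R,6E)-3,7,11-trimethyl-3-[(1S,6S)-3-methyl-6-(prop-1-en-2-yl)cyclohex-2-en-1-yl]dodeca-6,10-dienal F4. Wittig methylenation (Ph3PCH3Br, KOt-Bu, THF) gives the allyl-substituted hydrocarbon (3S,4S)-1-methyl-4-(prop-1-en-2-yl)-3-[(4R,7E)-4,8,12-trimethyltrideca-1,7,11-trien-4-yl]cyclohex-1-ene F5. Its unhindered terminal alkene is hydroborated with HBpin under the iridium catalysis of step 6 to give 15 directly, so step 7 is not needed.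

Step 5.
- What may go wrong: oxidative addition into a fully substituted, flanked enol triflate may be slow, and the tethered trisubstituted alkene may capture the alkenylpalladium intermediate (6-exo carbopalladation) before formate delivers hydride.
- Fallback, from 7 (through enolate 8) and back at 10: the enolate is trapped with ClP(O)(OEt)2 to give the diethyl enol phosphate F6. Its C-O bond is cleaved by dissolving-metal reduction (Li, NH3(l)/THF, t-BuOH, -78 °C, short contact). The second electron transfer outruns radical cyclisation, and the isolated alkenes should survive, giving 10.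

Further compounds
F1 | step 3 | dihydrocarvone 2,4,6-triisopropylbenzenesulfonylhydrazone | CC1CC[C@@H](CC1=NNS(=O)(=O)c2c(C(C)C)cc(C(C)C)cc2C(C)C)C(C)=C
F2 | step 3 | (3S)-6-methyl-3-(prop-1-en-2-yl)cyclohex-1-en-1-yllithium | CC1CC[C@@H](C=C1[Li])C(C)=C
F3 | step 3 | (3S)-1-iodo-6-methyl-3-(prop-1-en-2-yl)cyclohex-1-ene | CC1CC[C@@H](C=C1I)C(C)=C
F4 | step 6 | (3R,6E)-3,7,11-trimethyl-3-[(1S,6S)-3-methyl-6-(prop-1-en-2-yl)cyclohex-2-en-1-yl]dodeca-6,10-dienal | O=CC[C@@](C)(CC/C=C(\C)CCC=C(C)C)[C@H]1C=C(C)CC[C@@H]1C(=C)C
F5 | step 6 | (3S,4S)-1-methyl-4-(prop-1-en-2-yl)-3-[(4R,7E)-4,8,12-trimethyltrideca-1,7,11-trien-4-yl]cyclohex-1-ene | C=CC[C@@](C)(CC/C=C(\C)CCC=C(C)C)[C@H]1C=C(C)CC[C@@H]1C(=C)C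
F6 | step 5 | diethyl enol phosphate of 7 (C1=C2, carvone numbering) | C=C[C@@](C)(CC/C=C(\C)CCC=C(C)C)[C@H]1C(OP(=O)(OCC)OCC)=C(C)CC[C@@H]1C(=C)C
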